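**Retrosynthetic overview**

- The ring B phenol is unveiled last from an aryl bromide; until then the bromine acts as a masked OH that also deactivates ring B.
- The oxolane is the only ring and is formed once, in the penultimate step. DDQ abstracts hydride from C7–H of an acyclic (2S,3S)-dibenzylbutane-1,4-diol, and the resulting ring A O-methyl quinone-methide cation is captured by the C9′ hydroxyl, as in lignan biosynthesis. This sets C7.
- The diol comes from LiAlH4 reduction of an unsymmetrical 2,3-dibenzylsuccinate. Its C8–C8′ bond is made by one-electron oxidative cross-coupling of two C6C3 enolates (Evans imide plus tert-butyl ester), the counterpart of the radical 8–8′ coupling. This sets C8 and C8′.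
- The two C6C3 units come from 3-(3,4,5-trimethoxyphenyl)propanoic acid with (R)-4-benzyl-oxazolidin-2-one, and from 3-bromo-4,5-dimethoxybenzaldehyde with Meldrum's acid.

Assumption: these four building blocks are taken as commercial. Lignan locants are used throughout: C7–C8–C9 is the side chain on ring A (3,4,5-trimethoxyphenyl) and C7′–C8′–C9′ the side chain on ring B (3-bromo/3-hydroxy-4,5-dimethoxyphenyl).

**Route**

Step 1
Reactants: 1 3-bromo-4,5-dimethoxybenzaldehyde; 2 Meldrum's acid (2,2-dimethyl-1,3-dioxane-4,6-dione)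
Product: 5 3-(3-bromo-4,5-dimethoxyphenyl)propanoic acid, via benzylidene Meldrum's acid 3 (not isolated), via benzyl Meldrum's acid 4 (not isolated)
Conditions: HCO2H/Et3N (5:2), 100 °C; then aq. HCl
Reagents that add atoms: Meldrum's acid CC1(C)OC(=O)CC(=O)O1
Why: Knoevenagel condensation, conjugate reduction of the arylidene by formate (transfer hydrogenation) and hydrolytic decarboxylation run in one pot in triethylammonium formate; no stereocenter is formed and the aryl bromide is inert in the absence of palladium.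

Step 2
Reactants: 5 3-(3-bromo-4,5-dimethoxyphenyl)propanoic acid
Product: 6 tert-butyl 3-(3-bromo-4,5-dimethoxyphenyl)propanoate
Conditions: tert-butyl 2,2,2-trichloroacetimidate (2 equiv), BF3·OEt2 (5 mol%), CH2Cl2/cyclohexane, rt
Reagents that add atoms: tert-butyl 2,2,2-trichloroacetimidate CC(C)(C)OC(=N)C(Cl)(Cl)Cl
Why: Acid-catalysed O-tert-butylation of the carboxylic acid by the trichloroacetimidate (tert-butyl cation transfer) gives an ester whose lithium enolate does not self-condense in step 4.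

Step 3
Reactants: 7 3-(3,4,5-trimethoxyphenyl)propanoic acid; 8 (R)-4-benzyl-1,3-oxazolidin-2-one
Product: 10 (4R)-4-benzyl-3-[3-(3,4,5-trimethoxyphenyl)propanoyl]-1,3-oxazolidin-2-one, via mixed pivalic anhydride 9 (not isolated)
Conditions: PivCl, Et3N, THF, −20 °C; then LiCl, 8, −20 °C → rt
Reagents that add atoms: (R)-4-benzyl-1,3-oxazolidin-2-one O=C1N[C@H](Cc2ccccc2)CO1
Why: N-acylation of the Evans auxiliary through the mixed anhydride (LiCl-promoted acyl transfer) leaves the auxiliary stereocenter untouched.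

Step 4
Reactants: 10 (4R)-4-benzyl-3-[3-(3,4,5-trimethoxyphenyl)propanoyl]-1,3-oxazolidin-2-one; 6 tert-butyl 3-(3-bromo-4,5-dimethoxyphenyl)propanoate
Product: 13 tert-butyl (2S,3S)-2-[(3-bromo-4,5-dimethoxyphenyl)methyl]-4-[(4R)-4-benzyl-2-oxo-1,3-oxazolidin-3-yl]-4-oxo-3-[(3,4,5-trimethoxyphenyl)methyl]butanoate, via lithium imide enolate 11 (not isolated), via lithium ester enolate 12 (not isolated)
Conditions: 10 (1 equiv), 6 (1.5 equiv), LDA (2.6 equiv), THF, −78 °C; then Fe(acac)3 (2.6 equiv), −78 °C → rt; chromatography to remove the C2 epimer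
Reagents that add atoms: none
Why: Intermolecular oxidative enolate heterocoupling, in which single-electron oxidation by Fe(acac)3 (trivalent iron) joins the two α-carbons as the phenoxy-radical 8–8′ coupling does in the plant; the chelated Z-enolate of the (R)-auxiliary reacts on the face away from its benzyl group to give 3S (C8) with high selectivity, while the syn 2S (C8′) arrangement is favoured only moderately, hence the chromatographic separation.

Step 5
Reactants: 13 tert-butyl (2S,3S)-2-[(3-bromo-4,5-dimethoxyphenyl)methyl]-4-[(4R)-4-benzyl-2-oxo-1,3-oxazolidin-3-yl]-4-oxo-3-[(3,4,5-trimethoxyphenyl)methyl]butanoate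
Product: 14 (2S,3S)-2-[(3-bromo-4,5-dimethoxyphenyl)methyl]-3-[(3,4,5-trimethoxyphenyl)methyl]butane-1,4-diol
Conditions: LiAlH4 (4 equiv), THF, 0 °C → rt; Fieser work-up
Reagents that add atoms: none
Why: Hydride reduction of imide and ester (LiAlH4) gives the 1,4-diol and releases the auxiliary; reduction is faster than enolisation so both stereocenters are kept, and the aryl bromide survives at or below rt.

Step 6
Reactants: 14 (2S,3S)-2-[(3-bromo-4,5-dimethoxyphenyl)methyl]-3-[(3,4,5-trimethoxyphenyl)methyl]butane-1,4-diol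
Product: 16 [(2R,3S,4S)-4-[(3-bromo-4,5-dimethoxyphenyl)methyl]-2-(3,4,5-trimethoxyphenyl)oxolan-3-yl]methanol, via ring A benzylic cation 15 (not isolated)
Conditions: DDQ (1.1 equiv), 4 Å MS, ClCH2CH2Cl, rt → 50 °C
Reagents that add atoms: none
Why: Proposed new method: site-selective DDQ dehydrogenative etherification, in which DDQ forms its charge-transfer complex with the more electron-rich ring A and abstracts hydride from C7–H (ring B is deactivated by bromine, which also suppresses Friedel–Crafts closure to an aryltetralin) to give the O-methyl p-quinone-methide cation 15, the electrophile that the 9′-OH traps in lignan biosynthesis; 5-exo capture by the C9′ hydroxyl places the aryl group trans to the C8 hydroxymethyl group (pseudo-equatorial substituents in the envelope transition state, also the thermodynamic isomer) and so sets C7 as R; the closest known reaction types are the DDQ oxidative cyclisation of secoisolariciresinol-type diols to lariciresinol-type oxolanes and DDQ benzylic C–H etherification of p-methoxyalkylarenes.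

Step 7
Reactants: 16 [(2R,3S,4S)-4-[(3-bromo-4,5-dimethoxyphenyl)methyl]-2-(3,4,5-trimethoxyphenyl)oxolan-3-yl]methanol
Product: 17 5-{[(3S,4S,5R)-4-(hydroxymethyl)-5-(3,4,5-trimethoxyphenyl)oxolan-3-yl]methyl}-2,3-dimethoxyphenol (CNP0121704.1)
Conditions: Pd2(dba)3 (2 mol%), tBuXPhos (8 mol%), KOH (4 equiv), 1,4-dioxane/H2O (1:1), 100 °C; then 1 M HCl
Reagents that add atoms: potassium hydroxide [K+].[OH-]
Why: Palladium-catalysed hydroxylation of the aryl bromide (Buchwald-type C–O coupling: oxidative addition to zerovalent palladium, bromide/hydroxide exchange, C–O reductive elimination from the bulky biarylphosphine complex) touches no stereocenter, and the benzylic ether, methyl ethers and primary alcohol tolerate aqueous base.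

**Compound list**

1 | 3-bromo-4,5-dimethoxybenzaldehyde | COc1cc(C=O)cc(Br)c1OC | starting material
2 | Meldrum's acid (2,2-dimethyl-1,3-dioxane-4,6-dione) | CC1(C)OC(=O)CC(=O)O1 | starting material
3 | 5-[(3-bromo-4,5-dimethoxyphenyl)methylidene]-2,2-dimethyl-1,3-dioxane-4,6-dione | COc1cc(C=C2C(=O)OC(C)(C)OC2=O)cc(Br)c1OC | intermediate
4 | 5-[(3-bromo-4,5-dimethoxyphenyl)methyl]-2,2-dimethyl-1,3-dioxane-4,6-dione | COc1cc(CC2C(=O)OC(C)(C)OC2=O)cc(Br)c1OC | intermediate
5 | 3-(3-bromo-4,5-dimethoxyphenyl)propanoic acid | COc1cc(CCC(=O)O)cc(Br)c1OC | intermediate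
6 | tert-butyl 3-(3-bromo-4,5-dimethoxyphenyl)propanoate | COc1cc(CCC(=O)OC(C)(C)C)cc(Br)c1OC | intermediate
7 | 3-(3,4,5-trimethoxyphenyl)propanoic acid | COc1cc(CCC(=O)O)cc(OC)c1OC | starting material
8 | (R)-4-benzyl-1,3-oxazolidin-2-one | O=C1N[C@H](Cc2ccccc2)CO1 | starting material
9 | 2,2-dimethylpropanoic 3-(3,4,5-trimethoxyphenyl)propanoic anhydride (mixed pivalic anhydride) | COc1cc(CCC(=O)OC(=O)C(C)(C)C)cc(OC)c1OC | intermediate
10 | (4R)-4-benzyl-3-[3-(3,4,5-trimethoxyphenyl)propanoyl]-1,3-oxazolidin-2-one | COc1cc(CCC(=O)N2[C@H](Cc3ccccc3)COC2=O)cc(OC)c1OC | intermediate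
11 | lithium (Z)-enolate of 10 (OLi cis to the benzylic CH2) | COc1cc(C/C=C(\O[Li])N2[C@H](Cc3ccccc3)COC2=O)cc(OC)c1OC | intermediate
12 | lithium enolate of 6 (OLi trans to the benzylic CH2) | COc1cc(C/C=C(/O[Li])OC(C)(C)C)cc(Br)c1OC | intermediate
13 | tert-butyl (2S,3S)-2-[(3-bromo-4,5-dimethoxyphenyl)methyl]-4-[(4R)-4-benzyl-2-oxo-1,3-oxazolidin-3-yl]-4-oxo-3-[(3,4,5-trimethoxyphenyl)methyl]butanoate | COc1cc(C[C@H](C(=O)OC(C)(C)C)[C@@H](C(=O)N2[C@H](Cc3ccccc3)COC2=O)Cc4cc(OC)c(OC)c(OC)c4)cc(Br)c1OC | intermediate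
14 | (2S,3S)-2-[(3-bromo-4,5-dimethoxyphenyl)methyl]-3-[(3,4,5-trimethoxyphenyl)methyl]butane-1,4-diol | COc1cc(C[C@H](CO)[C@@H](CO)Cc2cc(OC)c(OC)c(OC)c2)cc(Br)c1OC | intermediate
15 | C7 benzylic cation of 14 on ring A (O-methyl p-quinone-methide cation) | COc1cc(C[C@H](CO)[C@@H](CO)[CH+]c2cc(OC)c(OC)c(OC)c2)cc(Br)c1OC | intermediate
16 | [(2R,3S,4S)-4-[(3-bromo-4,5-dimethoxyphenyl)methyl]-2-(3,4,5-trimethoxyphenyl)oxolan-3-yl]methanol (aryl and CH2OH trans, CH2OH and benzyl cis) | COc1cc(C[C@@H]2CO[C@@H](c3cc(OC)c(OC)c(OC)c3)[C@@H]2CO)cc(Br)c1OC | intermediate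
17 | 5-{[(3S,4S,5R)-4-(hydroxymethyl)-5-(3,4,5-trimethoxyphenyl)oxolan-3-yl]methyl}-2,3-dimethoxyphenol | COc1cc(C[C@@H]2CO[C@@H](c3cc(OC)c(OC)c(OC)c3)[C@@H]2CO)cc(O)c1OC | target

**Totals and risks**

Total step count: 7. Longest linear sequence: 6 steps (1 → 5 → 6 → 13 → 14 → 16 → 17); ring A enters through one side step (step 3).

Most likely to fail, in order: step 6, step 4, step 7.

Step 6 (DDQ ring closure). The risks are incomplete discrimination between C7–H and C7′–H, and over-oxidation of the product's benzylic ether C–H. The fallback installs the C7 oxygen by an aldol reaction instead of C–H oxidation; it sets out from 5 and comes back at 16. Acid 5 is acylated onto 8 as in step 3 to give (4R)-4-benzyl-3-[3-(3-bromo-4,5-dimethoxyphenyl)propanoyl]-1,3-oxazolidin-2-one F4. NaHMDS in THF at −78 °C gives its sodium (Z)-enolate F5, and Evans alkylation with tert-butyl bromoacetate gives tert-butyl (3S)-3-[(3-bromo-4,5-dimethoxyphenyl)methyl]-4-[(4R)-4-benzyl-2-oxo-1,3-oxazolidin-3-yl]-4-oxobutanoate F6. LiBH4/MeOH in THF at 0 °C reduces only the imide to tert-butyl (3S)-3-[(3-bromo-4,5-dimethoxyphenyl)methyl]-4-hydroxybutanoate F7, which closes with catalytic pTsOH to (4S)-4-[(3-bromo-4,5-dimethoxyphenyl)methyl]oxolan-2-one F8. LiHMDS at −78 °C gives the lithium lactone enolate F9, which adds to commercial 3,4,5-trimethoxybenzaldehyde anti to the benzyl group to give (3R,4S)-4-[(3-bromo-4,5-dimethoxyphenyl)methyl]-3-[hydroxy(3,4,5-trimethoxyphenyl)methyl]oxolan-2-one F10 as a mixture of carbinol epimers. LiAlH4 gives (2S,3S)-2-[(3-bromo-4,5-dimethoxyphenyl)methyl]-3-[hydroxy(3,4,5-trimethoxyphenyl)methyl]butane-1,4-diol F11. Catalytic camphorsulfonic acid in CH2Cl2 ionises the benzylic alcohol of either epimer to the same cation 15, which closes to 16. This sequence also avoids the oxidative coupling of step 4.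

Step 4 (oxidative heterocoupling). The risks are modest diastereoselectivity at C8′ (C2 of 13) and competing homocoupling. The fallback replaces kinetic control at C8′ by thermodynamic control in a lactone; it sets out from 13, taken on as the unseparated mixture with its C2 epimer, and comes back at 14. LiBH4/MeOH in THF at 0 °C reduces only the imide to give tert-butyl (3S)-2-[(3-bromo-4,5-dimethoxyphenyl)methyl]-4-hydroxy-3-[(3,4,5-trimethoxyphenyl)methyl]butanoate F1 as C2 epimers. Catalytic pTsOH in toluene closes it to (4S)-3-[(3-bromo-4,5-dimethoxyphenyl)methyl]-4-[(3,4,5-trimethoxyphenyl)methyl]oxolan-2-one F2 as C3 epimers. DBU in toluene at 80 °C equilibrates the α-carbon to the trans lactone (3S,4S)-3-[(3-bromo-4,5-dimethoxyphenyl)methyl]-4-[(3,4,5-trimethoxyphenyl)methyl]oxolan-2-one F3. LiAlH4 in THF then gives 14.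

Step 7 (Pd hydroxylation). The risk is hydrodebromination or ether formation through the free primary alcohol on this electron-rich, ortho-substituted bromide. The fallback goes through a C–B bond; it sets out from 16 and comes back at 17. Miyaura borylation (Pd(dppf)Cl2, bis(pinacolato)diboron, KOAc, 1,4-dioxane, 90 °C) gives [(2R,3S,4S)-4-{[3,4-dimethoxy-5-(4,4,5,5-tetramethyl-1,3,2-dioxaborolan-2-yl)phenyl]methyl}-2-(3,4,5-trimethoxyphenyl)oxolan-3-yl]methanol F12. Oxidation with NaBO3·4H2O in THF/H2O at rt gives 17.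

**Further compounds**

F1 | step 4 | tert-butyl (3S)-2-[(3-bromo-4,5-dimethoxyphenyl)methyl]-4-hydroxy-3-[(3,4,5-trimethoxyphenyl)methyl]butanoate (C2 epimers) | COc1cc(CC(C(=O)OC(C)(C)C)[C@@H](CO)Cc2cc(OC)c(OC)c(OC)c2)cc(Br)c1OC
F2 | step 4 | (4S)-3-[(3-bromo-4,5-dimethoxyphenyl)methyl]-4-[(3,4,5-trimethoxyphenyl)methyl]oxolan-2-one (C3 epimers) | COc1cc(CC2C(=O)OC[C@H]2Cc3cc(OC)c(OC)c(OC)c3)cc(Br)c1OC
F3 | step 4 | (3S,4S)-3-[(3-bromo-4,5-dimethoxyphenyl)methyl]-4-[(3,4,5-trimethoxyphenyl)methyl]oxolan-2-one (trans) | COc1cc(C[C@@H]2C(=O)OC[C@H]2Cc3cc(OC)c(OC)c(OC)c3)cc(Br)c1OC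
F4 | step 6 | (4R)-4-benzyl-3-[3-(3-bromo-4,5-dimethoxyphenyl)propanoyl]-1,3-oxazolidin-2-one | COc1cc(CCC(=O)N2[C@H](Cc3ccccc3)COC2=O)cc(Br)c1OC
F5 | step 6 | sodium (Z)-enolate of F4 | COc1cc(C/C=C(\O[Na])N2[C@H](Cc3ccccc3)COC2=O)cc(Br)c1OC
F6 | step 6 | tert-butyl (3S)-3-[(3-bromo-4,5-dimethoxyphenyl)methyl]-4-[(4R)-4-benzyl-2-oxo-1,3-oxazolidin-3-yl]-4-oxobutanoate | COc1cc(C[C@@H](CC(=O)OC(C)(C)C)C(=O)N2[C@H](Cc3ccccc3)COC2=O)cc(Br)c1OC
F7 | step 6 | tert-butyl (3S)-3-[(3-bromo-4,5-dimethoxyphenyl)methyl]-4-hydroxybutanoate | COc1cc(C[C@@H](CC(=O)OC(C)(C)C)CO)cc(Br)c1OC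
F8 | step 6 | (4S)-4-[(3-bromo-4,5-dimethoxyphenyl)methyl]oxolan-2-one | COc1cc(C[C@@H]2COC(=O)C2)cc(Br)c1OC
F9 | step 6 | lithium enolate of F8 | COc1cc(C[C@@H]2COC(O[Li])=C2)cc(Br)c1OC
F10 | step 6 | (3R,4S)-4-[(3-bromo-4,5-dimethoxyphenyl)methyl]-3-[hydroxy(3,4,5-trimethoxyphenyl)methyl]oxolan-2-one (carbinol epimers) | COc1cc(C[C@@H]2COC(=O)[C@H]2C(O)c3cc(OC)c(OC)c(OC)c3)cc(Br)c1OC
F11 | step 6 | (2S,3S)-2-[(3-bromo-4,5-dimethoxyphenyl)methyl]-3-[hydroxy(3,4,5-trimethoxyphenyl)methyl]butane-1,4-diol (carbinol epimers) | COc1cc(C[C@H](CO)[C@@H](CO)C(O)c2cc(OC)c(OC)c(OC)c2)cc(Br)c1OC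
F12 | step 7 | [(2R,3S,4S)-4-{[3,4-dimethoxy-5-(4,4,5,5-tetramethyl-1,3,2-dioxaborolan-2-yl)phenyl]methyl}-2-(3,4,5-trimethoxyphenyl)oxolan-3-yl]methanol | COc1cc(C[C@@H]2CO[C@@H](c3cc(OC)c(OC)c(OC)c3)[C@@H]2CO)cc(B3OC(C)(C)C(C)(C)O3)c1OC
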